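Germacranolide numbering is used (carbocycle C1–C10; lactone C6–O–C12(=O)–C11(=C13)–C7; ester on O8; C14/C15 hydroxymethyls). The route rests on the C6–C7 bond, which belongs to both the ten-membered carbocycle and the γ-lactone and joins two acceptor carbons, the carbinol carbon C6 and the acrylate β-carbon C7. A chromium(II) Barbier closure of an open-chain aldehyde carrying a (Z)-2-(bromomethyl)enoate forms this bond with polarity reversal at C7 and, in one operation, closes the carbocycle, sets C6 and C7 under control of C8 and lactonises to the α-methylene lactone. The precursor, with C4 and C8 already set, comes from E-selective olefination of an Evans-derived aldehyde with a glycidol-derived phosphono lactone.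

Key step: step 18

Remark: PMB = 4-methoxybenzyl, TBDPS = tert-butyldiphenylsilyl. Condensed formulas of open-chain compounds are written from C6 to C7, and their descriptors (4S,8R,1(10)E) refer to the numbering above.

Step 1
Reactants: 1 (S)-4-benzyloxazolidin-2-one; 2 pent-4-enoyl chloride
Product: 3 (S)-4-benzyl-3-(pent-4-enoyl)oxazolidin-2-one
Conditions: n-BuLi, THF, −78 °C; then 2, −78 → 0 °C
Reagents that add atoms: none
Why: N-acylation of the lithiated oxazolidinone by the acid chloride (attachment of the Evans auxiliary) is a standard acyl substitution and creates no stereocentre.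

Step 2
Reactants: 3 (S)-4-benzyl-3-(pent-4-enoyl)oxazolidin-2-one; 4 acrylonitrile
Product: 5 (S)-4-benzyl-3-[(2S)-2-(2-cyanoethyl)pent-4-enoyl]oxazolidin-2-one
Conditions: TiCl4, i-Pr2NEt, CH2Cl2, 0 °C; then 4, 0 °C
Reagents that add atoms: none
Why: Evans asymmetric Michael addition: the chelated (Z)-chlorotitanium enolate should add to acrylonitrile on the face away from the benzyl group, which sets the future C4 as S.

Step 3
Reactants: 5 (S)-4-benzyl-3-[(2S)-2-(2-cyanoethyl)pent-4-enoyl]oxazolidin-2-one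
Product: 6 (4S)-4-(hydroxymethyl)hept-6-enenitrile
Conditions: NaBH4, THF/H2O (4:1), 0 °C → rt
Reagents that add atoms: none
Why: Borohydride reductive cleavage of the N-acyloxazolidinone (hydride attack at the exocyclic imide carbonyl) should free the C15 alcohol and the auxiliary while nitrile and alkene stay untouched.

Step 4
Reactants: 6 (4S)-4-(hydroxymethyl)hept-6-enenitrile
Product: 7 (4S)-4-{[tert-butyl(diphenyl)silyl]oxymethyl}hept-6-enenitrile
Conditions: TBDPSCl, imidazole, CH2Cl2, rt
Reagents that add atoms: tert-butyl(chloro)diphenylsilane, CC(C)(C)[Si](Cl)(c1ccccc1)c1ccccc1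
Why: Imidazole-promoted silyl ether formation at the primary alcohol protects O15 for the whole route.

Step 5
Reactants: 7 (4S)-4-{[tert-butyl(diphenyl)silyl]oxymethyl}hept-6-enenitrile
Product: 9 (4S)-4-{[tert-butyl(diphenyl)silyl]oxymethyl}-6,6-dimethoxyhexanenitrile, via aldehyde 8 (not isolated)
Conditions: O3, CH2Cl2/MeOH, −78 °C; Me2S, → rt; then CH(OMe)3, PPTS, rt
Reagents that add atoms: ozone, O=[O+][O-] (carbonyl oxygen of 8); trimethyl orthoformate, COC(OC)OC (both methoxy groups of 9)
Why: Ozonolysis of the only alkene with reductive work-up gives aldehyde 8, which is acetalised in the same flask so that C6 stays masked until step 17.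

Step 6
Reactants: 9 (4S)-4-{[tert-butyl(diphenyl)silyl]oxymethyl}-6,6-dimethoxyhexanenitrile
Product: 10 (4S)-4-{[tert-butyl(diphenyl)silyl]oxymethyl}-6,6-dimethoxyhexanal
Conditions: DIBAL-H, toluene, −78 °C; aq. Rochelle salt
Reagents that add atoms: water, O (aldehyde oxygen, on hydrolysis of the aluminium aldimine)
Why: DIBAL-H adds once to the nitrile at low temperature and the aluminium aldimine is hydrolysed on work-up (nitrile-to-aldehyde reduction), the acetal and silyl ether being inert.

Step 7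
Reactants: 11 (S)-glycidol
Product: 12 (R)-2-{[(4-methoxybenzyl)oxy]methyl}oxirane
Conditions: NaH, PMBCl, n-Bu4NI (cat.), THF, 0 °C → rt
Reagents that add atoms: 4-methoxybenzyl chloride, COc1ccc(CCl)cc1
Why: Williamson etherification of the alkoxide leaves the epoxide carbon untouched, the descriptor changing from S to R only by the CIP rules.

Step 8
Reactants: 12 (R)-2-{[(4-methoxybenzyl)oxy]methyl}oxirane; 13 triethyl phosphonoacetate
Product: 14 diethyl [(5R)-5-{[(4-methoxybenzyl)oxy]methyl}-2-oxooxolan-3-yl]phosphonate (both C3 epimers)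
Conditions: NaH, 13, DME, 0 °C; then 12, 85 °C
Reagents that add atoms: none
Why: The phosphonoacetate carbanion should open the epoxide at its CH2 terminus (SN2) and the alkoxide then lactonises onto the ethyl ester (epoxide alkylation–lactonisation), so C8 keeps its configuration and the C3 epimers do not matter.

Step 9
Reactants: 14 diethyl [(5R)-5-{[(4-methoxybenzyl)oxy]methyl}-2-oxooxolan-3-yl]phosphonate; 10 (4S)-4-{[tert-butyl(diphenyl)silyl]oxymethyl}-6,6-dimethoxyhexanal
Product: 15 (3E,5R)-3-[(4S)-4-(TBDPSOCH2)-6,6-dimethoxyhexylidene]-5-(PMBOCH2)oxolan-2-one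
Conditions: NaH, THF, 0 °C; then 10, 0 °C → rt
Reagents that add atoms: none
Why: Horner–Wadsworth–Emmons olefination of the α-phosphono lactone is expected to favour the E-alkylidene lactone (chain trans to the carbonyl), which is the C2/C9-cis geometry of the target's C1=C10 bond, the minor Z isomer being removed by chromatography.

Step 10
Reactants: 15 (3E,5R)-3-[(4S)-4-(TBDPSOCH2)-6,6-dimethoxyhexylidene]-5-(PMBOCH2)oxolan-2-one
Product: 16 diol (MeO)2CH–CH2–CH(CH2OTBDPS)–CH2CH2–CH=C(CH2OH)–CH2–CH(OH)–CH2OPMB (4S,8R,1(10)E)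
Conditions: DIBAL-H (5 equiv), CH2Cl2, −78 → 0 °C; aq. Rochelle salt
Reagents that add atoms: none
Why: DIBAL-H 1,2-reduction of the conjugated lactone through the lactol gives the allylic O14 alcohol and frees O8–H without touching acetal, PMB or silyl ether.

Step 11
Reactants: 16 diol (MeO)2CH–CH2–CH(CH2OTBDPS)–CH2CH2–CH=C(CH2OH)–CH2–CH(OH)–CH2OPMB
Product: 17 secondary alcohol (MeO)2CH–CH2–CH(CH2OTBDPS)–CH2CH2–CH=C(CH2OTBDPS)–CH2–CH(OH)–CH2OPMB (4S,8R,1(10)E)
Conditions: TBDPSCl (1.05 equiv), imidazole, CH2Cl2, 0 °C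
Reagents that add atoms: tert-butyl(chloro)diphenylsilane, CC(C)(C)[Si](Cl)(c1ccccc1)c1ccccc1
Why: Chemoselective silylation: the bulky silyl chloride should react at the primary allylic hydroxyl and leave the secondary C8 hydroxyl free.

Step 12
Reactants: 17 secondary alcohol (MeO)2CH–CH2–CH(CH2OTBDPS)–CH2CH2–CH=C(CH2OTBDPS)–CH2–CH(OH)–CH2OPMB
Product: 18 p-methoxybenzylidene acetal (MeO)2CH–CH2–CH(CH2OTBDPS)–CH2CH2–CH=C(CH2OTBDPS)–CH2–[(4R)-2-(4-methoxyphenyl)-1,3-dioxolan-4-yl] (acetal epimers)
Conditions: DDQ, 4 Å MS, CH2Cl2, 0 °C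
Reagents that add atoms: none
Why: DDQ oxidises the PMB ether to an oxocarbenium ion that the neighbouring free C8 hydroxyl traps under anhydrous conditions (oxidative p-methoxybenzylidene acetal formation), which moves the protecting group towards O8.

Step 13
Reactants: 18 p-methoxybenzylidene acetal spanning O7 and O8
Product: 19 primary alcohol (MeO)2CH–CH2–CH(CH2OTBDPS)–CH2CH2–CH=C(CH2OTBDPS)–CH2–CH(OPMB)–CH2OH (4S,8R,1(10)E)
Conditions: DIBAL-H, CH2Cl2, −78 → 0 °C
Reagents that add atoms: none
Why: Regioselective reductive acetal opening: DIBAL-H coordinates the less hindered O7 and delivers hydride to the acetal carbon, which should leave the PMB ether on the secondary O8 and free the primary C7 alcohol.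

Step 14
Reactants: 19 primary alcohol (MeO)2CH–CH2–CH(CH2OTBDPS)–CH2CH2–CH=C(CH2OTBDPS)–CH2–CH(OPMB)–CH2OH
Product: 20 aldehyde (MeO)2CH–CH2–CH(CH2OTBDPS)–CH2CH2–CH=C(CH2OTBDPS)–CH2–CH(OPMB)–CHO (4S,8R,1(10)E)
Conditions: Dess–Martin periodinane, NaHCO3, CH2Cl2, 0 °C → rt
Reagents that add atoms: none
Why: Buffered Dess–Martin oxidation gives the α-alkoxy aldehyde under non-epimerising conditions.

Step 15
Reactants: 20 aldehyde (MeO)2CH–CH2–CH(CH2OTBDPS)–CH2CH2–CH=C(CH2OTBDPS)–CH2–CH(OPMB)–CHO; 21 methyl acrylate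
Product: 22 hydroxy ester (MeO)2CH–CH2–CH(CH2OTBDPS)–CH2CH2–CH=C(CH2OTBDPS)–CH2–CH(OPMB)–CH(OH)–C(=CH2)CO2Me (4S,8R,1(10)E; both C7 epimers)
Conditions: DABCO (1 equiv), 21 (neat, excess), MeOH (cat.), rt
Reagents that add atoms: none
Why: Morita–Baylis–Hillman reaction: the inductively activated α-alkoxy aldehyde is attacked by the DABCO–acrylate zwitterion, and the new carbinol centre (C7, both epimers) is irrelevant because it becomes sp2 in step 16.

Step 16
Reactants: 22 hydroxy ester (Morita–Baylis–Hillman adduct)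
Product: 23 allylic bromide (MeO)2CH–CH2–CH(CH2OTBDPS)–CH2CH2–CH=C(CH2OTBDPS)–CH2–CH(OPMB)–CH=C(CH2Br)CO2Me (4S,8R,1(10)E,7Z)
Conditions: NBS, Me2S, CH2Cl2, 0 °C → rt
Reagents that add atoms: N-bromosuccinimide, O=C1CCC(=O)N1Br (bromine)
Why: Corey–Kim-type activation of the allylic alcohol followed by SN2′ attack of bromide (bromination with allylic transposition) should give the thermodynamically preferred (Z)-2-(bromomethyl)enoate, in which C8 is cis to CH2Br.

Step 17
Reactants: 23 allylic bromide with C6 dimethyl acetal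
Product: 24 bromo aldehyde OHC–CH2–CH(CH2OTBDPS)–CH2CH2–CH=C(CH2OTBDPS)–CH2–CH(OPMB)–CH=C(CH2Br)CO2Me (4S,8R,1(10)E,7Z)
Conditions: TsOH·H2O (cat.), acetone/H2O (10:1), rt
Reagents that add atoms: water, O (aldehyde oxygen)
Why: Acid-catalysed acetal hydrolysis frees the C6 aldehyde, while TBDPS ethers, PMB ether and the allylic bromide tolerate dilute TsOH at room temperature.

Step 18
Reactants: 24 bromo aldehyde OHC–CH2–CH(CH2OTBDPS)–CH2CH2–CH=C(CH2OTBDPS)–CH2–CH(OPMB)–CH=C(CH2Br)CO2Me
Product: 26 8-O-PMB-14,15-bis-O-TBDPS derivative of the 8-deacyl target lactone (ten-membered ring and trans-fused α-methylene lactone; all stereocentres as in the target), via ring-closed hydroxy ester 25 (not isolated)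
Conditions: CrCl2 (8 equiv), degassed DMF, rt, 24 added by syringe pump (final about 3 mM); then PPTS (cat.), 40 °C, same flask
Reagents that add atoms: none
Why: CrCl2 reduces the C13–Br bond in two one-electron steps to a (Z)-allylchromium(III) species, which adds through its γ-carbon C7 to the chromium-bound C6 aldehyde (SE2′, the double bond moving to C11=C13), and the resulting Cr(III) alkoxide 25 acylates on the C12 methyl ester. The closest known reaction type is the intramolecular Nozaki–Hiyama–Kishi (chromium Barbier) 2-(alkoxycarbonyl)allylation of an aldehyde, the macrocyclic form of the Dreiding–Schmidt α-methylene lactone synthesis. The carbocycle closes by a ten-membered addition that is exo at the carbonyl with the allyl π-bond left exocyclic, and the lactone by 5-exo-trig acyl substitution. C7 is controlled by the C8 stereocentre: the PMB ether oxygen should chelate chromium in the Z-allyl species, so that the reaction runs through a boat-like bicyclic transition state (Cr bridged to C7 by C13–C11, O6–C6 and O8–C8) in which C9 points to the aldehyde bridge; C6 is controlled by the same transition state, where the C5 chain lies anti to C8 to avoid a C5/C9 syn-pentane contact, which makes the addition anti (6,7-trans). The step needs anti addition on the C7 face syn to C9 and ring closure in preference to oligomerisation; the (Z)-bromide with its chelating ether, the cis C1=C10 olefin that folds the chain, and slow addition at high dilution should secure them.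

Step 19
Reactants: 26 8-O-PMB-14,15-bis-O-TBDPS lactone
Product: 27 8-hydroxy-14,15-bis-O-TBDPS lactone (8-deacyl target as its bis-silyl ether)
Conditions: DDQ, CH2Cl2/pH 7 buffer (10:1), 0 °C → rt
Reagents that add atoms: none
Why: Oxidative PMB ether cleavage (DDQ, hydride abstraction then hydrolysis of the hemiacetal) frees O8–H, the TBDPS ethers and both electron-poor alkenes being inert.

Step 20
Reactants: 27 8-hydroxy-14,15-bis-O-TBDPS lactone; 28 methacrylic anhydride
Product: 29 14,15-bis-O-TBDPS ether of the target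
Conditions: Et3N, DMAP (cat.), CH2Cl2, 0 °C → rt
Reagents that add atoms: none
Why: DMAP-catalysed acylation of the only free hydroxyl with the anhydride (nucleophilic catalysis) installs the methacrylate with retention at C8.

Step 21
Reactants: 29 14,15-bis-O-TBDPS ether of the target
Product: 30 CNP0546547.2 (target)
Conditions: HF·pyridine, pyridine/THF, 0 °C → rt
Reagents that add atoms: none
Why: Fluoride-mediated Si–O cleavage with buffered HF·pyridine removes both TBDPS groups without the basic conditions that could cause conjugate addition to the methacrylate or the α-methylene lactone.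

Compound list

1 | (S)-4-benzyloxazolidin-2-one | O=C1N[C@@H](Cc2ccccc2)CO1 | starting material
2 | pent-4-enoyl chloride | C=CCCC(=O)Cl | starting material
3 | (S)-4-benzyl-3-(pent-4-enoyl)oxazolidin-2-one | O=C(CCC=C)N1[C@@H](Cc2ccccc2)COC1=O | intermediate
4 | acrylonitrile | C=CC#N | starting material
5 | (S)-4-benzyl-3-[(2S)-2-(2-cyanoethyl)pent-4-enoyl]oxazolidin-2-one | N#CCC[C@H](C(=O)N1[C@@H](Cc2ccccc2)COC1=O)CC=C | intermediate
6 | (4S)-4-(hydroxymethyl)hept-6-enenitrile | N#CCC[C@H](CO)CC=C | intermediate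
7 | (4S)-4-{[tert-butyl(diphenyl)silyl]oxymethyl}hept-6-enenitrile | N#CCC[C@H](CO[Si](c1ccccc1)(c1ccccc1)C(C)(C)C)CC=C | intermediate
8 | (4S)-4-{[tert-butyl(diphenyl)silyl]oxymethyl}-6-oxohexanenitrile (aldehyde, not isolated) | N#CCC[C@H](CO[Si](c1ccccc1)(c1ccccc1)C(C)(C)C)CC=O | intermediate
9 | (4S)-4-{[tert-butyl(diphenyl)silyl]oxymethyl}-6,6-dimethoxyhexanenitrile | N#CCC[C@H](CO[Si](c1ccccc1)(c1ccccc1)C(C)(C)C)CC(OC)OC | intermediate
10 | (4S)-4-{[tert-butyl(diphenyl)silyl]oxymethyl}-6,6-dimethoxyhexanal | O=CCC[C@H](CO[Si](c1ccccc1)(c1ccccc1)C(C)(C)C)CC(OC)OC | intermediate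
11 | (S)-glycidol | OC[C@H]1CO1 | starting material
12 | (R)-2-{[(4-methoxybenzyl)oxy]methyl}oxirane | COc1ccc(COC[C@H]2CO2)cc1 | intermediate
13 | triethyl phosphonoacetate | CCOC(=O)CP(=O)(OCC)OCC | starting material
14 | diethyl [(5R)-5-{[(4-methoxybenzyl)oxy]methyl}-2-oxooxolan-3-yl]phosphonate (both C3 epimers) | CCOP(=O)(OCC)C1C[C@H](COCc2ccc(OC)cc2)OC1=O | intermediate
15 | (3E,5R)-3-[(4S)-4-(TBDPSOCH2)-6,6-dimethoxyhexylidene]-5-(PMBOCH2)oxolan-2-one | O=C1O[C@@H](COCc2ccc(OC)cc2)C/C1=C\CC[C@H](CO[Si](c2ccccc2)(c2ccccc2)C(C)(C)C)CC(OC)OC | intermediate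
16 | diol (MeO)2CH–CH2–CH(CH2OTBDPS)–CH2CH2–CH=C(CH2OH)–CH2–CH(OH)–CH2OPMB (4S,8R,1(10)E) | O[C@@H](COCc1ccc(OC)cc1)C/C(CO)=C\CC[C@H](CO[Si](c1ccccc1)(c1ccccc1)C(C)(C)C)CC(OC)OC | intermediate
17 | secondary alcohol, as 16 with O14 as TBDPS ether | O[C@@H](COCc1ccc(OC)cc1)C/C(CO[Si](c1ccccc1)(c1ccccc1)C(C)(C)C)=C\CC[C@H](CO[Si](c1ccccc1)(c1ccccc1)C(C)(C)C)CC(OC)OC | intermediate
18 | p-methoxybenzylidene acetal of O7/O8, (4R)-2-(4-methoxyphenyl)-1,3-dioxolane (acetal epimers) | COc1ccc(cc1)C1OC[C@H](O1)C/C(CO[Si](c1ccccc1)(c1ccccc1)C(C)(C)C)=C\CC[C@H](CO[Si](c1ccccc1)(c1ccccc1)C(C)(C)C)CC(OC)OC | intermediate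
19 | primary alcohol (MeO)2CH–CH2–CH(CH2OTBDPS)–CH2CH2–CH=C(CH2OTBDPS)–CH2–CH(OPMB)–CH2OH (4S,8R,1(10)E) | COc1ccc(CO[C@@H](CO)C/C(CO[Si](c2ccccc2)(c2ccccc2)C(C)(C)C)=C\CC[C@H](CO[Si](c2ccccc2)(c2ccccc2)C(C)(C)C)CC(OC)OC)cc1 | intermediate
20 | aldehyde, as 19 with C7 as CHO | COc1ccc(CO[C@@H](C=O)C/C(CO[Si](c2ccccc2)(c2ccccc2)C(C)(C)C)=C\CC[C@H](CO[Si](c2ccccc2)(c2ccccc2)C(C)(C)C)CC(OC)OC)cc1 | intermediate
21 | methyl acrylate | C=CC(=O)OC | starting material
22 | hydroxy ester, C7 carbinol bearing C(=CH2)CO2Me (both C7 epimers) | COc1ccc(CO[C@@H](C(O)C(=C)C(=O)OC)C/C(CO[Si](c2ccccc2)(c2ccccc2)C(C)(C)C)=C\CC[C@H](CO[Si](c2ccccc2)(c2ccccc2)C(C)(C)C)CC(OC)OC)cc1 | intermediate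
23 | (Z)-allylic bromide, C8H(OPMB)–CH=C(CH2Br)CO2Me with C6 dimethyl acetal | COc1ccc(CO[C@@H](/C=C(\CBr)C(=O)OC)C/C(CO[Si](c2ccccc2)(c2ccccc2)C(C)(C)C)=C\CC[C@H](CO[Si](c2ccccc2)(c2ccccc2)C(C)(C)C)CC(OC)OC)cc1 | intermediate
24 | (Z)-bromo aldehyde OHC–CH2–CH(CH2OTBDPS)–CH2CH2–CH=C(CH2OTBDPS)–CH2–CH(OPMB)–CH=C(CH2Br)CO2Me (4S,8R,1(10)E) | COc1ccc(CO[C@@H](/C=C(\CBr)C(=O)OC)C/C(CO[Si](c2ccccc2)(c2ccccc2)C(C)(C)C)=C\CC[C@H](CO[Si](c2ccccc2)(c2ccccc2)C(C)(C)C)CC=O)cc1 | intermediate
25 | ring-closed hydroxy ester: ten-membered carbocycle with C6–OH and C7–C(=CH2)CO2Me (drawn as the alcohol, present in the flask as its Cr(III) alkoxide; not isolated) | COc1ccc(CO[C@@H]2C/C(CO[Si](c3ccccc3)(c3ccccc3)C(C)(C)C)=C\CC[C@H](CO[Si](c3ccccc3)(c3ccccc3)C(C)(C)C)C[C@@H](O)[C@@H]2C(=C)C(=O)OC)cc1 | intermediate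
26 | 8-O-PMB-14,15-bis-O-TBDPS derivative of the 8-deacyl target lactone (stereocentres as in the target) | COc1ccc(CO[C@@H]2C/C(CO[Si](c3ccccc3)(c3ccccc3)C(C)(C)C)=C\CC[C@H](CO[Si](c3ccccc3)(c3ccccc3)C(C)(C)C)C[C@H]3OC(=O)C(=C)[C@H]23)cc1 | intermediate
27 | 8-hydroxy-14,15-bis-O-TBDPS lactone | O[C@@H]1C/C(CO[Si](c2ccccc2)(c2ccccc2)C(C)(C)C)=C\CC[C@H](CO[Si](c2ccccc2)(c2ccccc2)C(C)(C)C)C[C@H]2OC(=O)C(=C)[C@H]12 | intermediate
28 | methacrylic anhydride | C=C(C)C(=O)OC(=O)C(C)=C | starting material
29 | 14,15-bis-O-TBDPS ether of the target | C=C(C)C(=O)O[C@@H]1C/C(CO[Si](c2ccccc2)(c2ccccc2)C(C)(C)C)=C\CC[C@H](CO[Si](c2ccccc2)(c2ccccc2)C(C)(C)C)C[C@H]2OC(=O)C(=C)[C@H]12 | intermediate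
30 | CNP0546547.2 | C=C(C)C(=O)O[C@@H]1C/C(CO)=C\CC[C@H](CO)C[C@H]2OC(=O)C(=C)[C@H]12 | target

Total step count: 21. Longest linear sequence: 19 steps (steps 1–6, then 9–21); steps 7–8 make the second fragment.

Steps most likely to fail

Step 18. The ring-closing transition state may deliver the aldehyde with the opposite C6 topicity (syn addition), so that the carbinol forms with the wrong configuration; this is the least predictable selectivity of the route. The fallback sets out from 24 and comes back at 26. The chromium closure is stopped at the hydroxy-ester stage by cold neutral work-up without PPTS. The C6-epimeric hydroxy ester F1 is then inverted at C6 by a Mitsunobu reaction (4-nitrobenzoic acid, PPh3, DIAD, toluene, 0 °C) to the 4-nitrobenzoate F2. Methanolysis (K2CO3, MeOH, 0 °C) frees the C6 alkoxide, now of the right configuration, which closes the lactone to 26. C6 is then set by SN2 inversion instead of by the transition state.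

Step 15. The amine-catalysed addition is slow, and over that time the α-alkoxy aldehyde may enolise (epimerisation at C8) or decompose. The fallback sets out from 20 and comes back at 22 by vinylalumination instead of amine catalysis. Methyl propiolate is hydroaluminated with DIBAL-H (HMPA or N-methylmorpholine N-oxide as additive, THF, 0 °C) to [1-(methoxycarbonyl)vinyl]diisobutylaluminium F3, which should add to 20 at −78 °C within minutes under non-basic conditions and give the same hydroxy ester 22.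

Step 9. Kinetic E/Z control in the olefination may be poor, so that much material ends as the wrong alkene geometry. The fallback sets out from 14 and 10 and comes back at 15. The (Z)-alkylidene lactone F4 is not discarded but equilibrated to the more stable E isomer 15 by reversible thiyl-radical addition–elimination (PhSSPh cat., hν, benzene), so the geometry is set thermodynamically rather than kinetically.

Further compounds

F1 | step 18 | C6-epimeric ring-closed hydroxy ester (syn adduct) | COc1ccc(CO[C@@H]2C/C(CO[Si](c3ccccc3)(c3ccccc3)C(C)(C)C)=C\CC[C@H](CO[Si](c3ccccc3)(c3ccccc3)C(C)(C)C)C[C@H](O)[C@@H]2C(=C)C(=O)OC)cc1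
F2 | step 18 | C6 4-nitrobenzoate with inverted (target) configuration at C6 | COc1ccc(CO[C@@H]2C/C(CO[Si](c3ccccc3)(c3ccccc3)C(C)(C)C)=C\CC[C@H](CO[Si](c3ccccc3)(c3ccccc3)C(C)(C)C)C[C@@H](OC(=O)c3ccc(cc3)[N+](=O)[O-])[C@@H]2C(=C)C(=O)OC)cc1
F3 | step 15 | [1-(methoxycarbonyl)vinyl]diisobutylaluminium | COC(=O)C(=C)[Al](CC(C)C)CC(C)C
F4 | step 9 | (Z)-alkylidene lactone, geometric isomer of 15 | O=C1O[C@@H](COCc2ccc(OC)cc2)C/C1=C/CC[C@H](CO[Si](c2ccccc2)(c2ccccc2)C(C)(C)C)CC(OC)OC
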